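## Retrosynthetic overview

1. Feature used: in this (3R)-isoflavan, O2' of ring B can reach the benzylic C4 of ring C. Bonding O2' to C4 gives a cis-pterocarpan in which C3–C4 is the C3–C2 bond of a 2-aryl-2,3-dihydrobenzofuran. C3 can therefore be set by a carbene at C3 inserting into a C4–H bond of an O2'-benzyl ether.
2. Late stage: 7-O-desilylation. Dimethylpyran ring D comes from 4'-OH/C5' and 3-methylbut-2-enal. The 3'-prenyl group comes from an aromatic Claisen shift from O2', where C1' is blocked and only C3' is open.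
3. Middle: the 2'-hydroxyisoflavan comes from the pterocarpan by hydrogenolysis of C4–O2'. Ring C comes from Mitsunobu O1–C2 closure of the cis hydroxymethyl phenol.
4. Key: the cis-dihydrobenzofuran ester comes from the ring B aryldiazoacetate (C3–C4 bond). Its ether precursor joins halves made from 2,4-dihydroxyphenylacetic acid and 2,4-dihydroxybenzaldehyde.
5. Ring order: temporary dihydrofuran, then ring C, then the dihydrofuran is opened, then ring D.

Key step: step 8

Assumption: isoflavan numbering is used throughout (O1, C2, C3, C4, ring B primed). The sense of induction of Rh2(S-PTTL)4 is taken by analogy with simpler 2-(benzyloxy)phenyldiazoacetates, which lead to the (2R,3S)-cis ester; if the ortho-pivaloyloxy group reversed it, Rh2(R-PTTL)4 would be used with nothing else changed.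

## Route

Step 1
Reactants: 1 2,4-dihydroxyphenylacetic acid
Product: 2 methyl 2-(2,4-dihydroxyphenyl)acetate
Conditions: MeOH, H2SO4 (cat.), reflux
Reagents that add atoms: methanol, SMILES CO
Why: Fischer esterification; the large excess of methanol keeps the ortho-hydroxy acid on the open-ester side rather than the lactone side.

Step 2
Reactants: 2 methyl 2-(2,4-dihydroxyphenyl)acetate
Product: 3 methyl 2-[4-(tert-butyldimethylsilyloxy)-2-hydroxyphenyl]acetate
Conditions: TBSCl (1.0 equiv), imidazole, CH2Cl2–DMF, −10 to 0 °C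
Reagents that add atoms: tert-butyldimethylsilyl chloride, SMILES CC(C)(C)[Si](C)(C)Cl
Why: Chemoselective phenol silylation; the 4-OH is unhindered, whereas the 2-OH is flanked by the CH2CO2Me arm and hydrogen-bonded to its carbonyl, so one equivalent of TBSCl at low temperature should take the 4-position.

Step 3
Reactants: 4 2,4-dihydroxybenzaldehyde
Product: 5 2-hydroxy-4-(triisopropylsilyloxy)benzaldehyde
Conditions: TIPSCl (1.05 equiv), imidazole, CH2Cl2, 0 °C to rt
Reagents that add atoms: triisopropylsilyl chloride, SMILES CC(C)[Si](Cl)(C(C)C)C(C)C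
Why: Chemoselective silylation; the 2-OH is held in a strong hydrogen bond to the aldehyde and the 4-OH is the more acidic and accessible phenol, so the bulky chlorosilane should react only there.

Step 4
Reactants: 5 2-hydroxy-4-(triisopropylsilyloxy)benzaldehyde
Product: 6 2-formyl-5-(triisopropylsilyloxy)phenyl pivalate
Conditions: PivCl, Et3N, DMAP (cat.), CH2Cl2, 0 °C to rt
Reagents that add atoms: pivaloyl chloride, SMILES CC(C)(C)C(=O)Cl
Why: DMAP-catalysed acylation of the remaining phenol; the pivalate tolerates diazo transfer and the carbene step and later leaves in the same hydride step that reduces the ester.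

Step 5
Reactants: 6 2-formyl-5-(triisopropylsilyloxy)phenyl pivalate
Product: 7 2-(hydroxymethyl)-5-(triisopropylsilyloxy)phenyl pivalate
Conditions: BH3·THF, THF, −10 to 0 °C; aq. NH4Cl
Reagents that add atoms: none
Why: Borane reduction delivers the alcohol as a covalent borate and never as a free alkoxide, which should suppress the O-to-O pivaloyl shift and the quinone methide chemistry expected with basic borohydride, while aryl ester and aryl silyl ether are inert to BH3 at this temperature.

Step 6
Reactants: 3 methyl 2-[4-(tert-butyldimethylsilyloxy)-2-hydroxyphenyl]acetate; 7 2-(hydroxymethyl)-5-(triisopropylsilyloxy)phenyl pivalate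
Product: 8 methyl 2-[4-(tert-butyldimethylsilyloxy)-2-{[2-(pivaloyloxy)-4-(triisopropylsilyloxy)phenyl]methoxy}phenyl]acetate
Conditions: PPh3, DIAD, THF, 0 °C to rt
Reagents that add atoms: none
Why: Mitsunobu etherification joins O2' to the future C4 by SN2 displacement at the primary benzylic carbon under near-neutral conditions, which avoids both a labile 4-silyloxybenzyl bromide and a free phenoxide that could shuffle aryl silyl groups or lactonise onto the ester.

Step 7
Reactants: 8 methyl 2-[4-(tert-butyldimethylsilyloxy)-2-{[2-(pivaloyloxy)-4-(triisopropylsilyloxy)phenyl]methoxy}phenyl]acetate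
Product: 9 methyl 2-diazo-2-[4-(tert-butyldimethylsilyloxy)-2-{[2-(pivaloyloxy)-4-(triisopropylsilyloxy)phenyl]methoxy}phenyl]acetate
Conditions: p-ABSA, DBU, dry MeCN, 0 °C to rt
Reagents that add atoms: 4-acetamidobenzenesulfonyl azide, SMILES CC(=O)Nc1ccc(cc1)S(=O)(=O)N=[N+]=[N-]
Why: Regitz diazo transfer; DBU deprotonates the doubly activated arylacetate CH2 and the sulfonyl azide hands over N2, a standard entry to aryldiazoacetates that in dry medium leaves the pivalate and aryl silyl ethers alone.

Step 8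
Reactants: 9 methyl 2-diazo-2-[4-(tert-butyldimethylsilyloxy)-2-{[2-(pivaloyloxy)-4-(triisopropylsilyloxy)phenyl]methoxy}phenyl]acetate
Product: 11 methyl (2R,3S)-cis-6-(tert-butyldimethylsilyloxy)-2-[2-(pivaloyloxy)-4-(triisopropylsilyloxy)phenyl]-2,3-dihydrobenzofuran-3-carboxylate, via rhodium carbene 10 (not isolated)
Conditions: Rh2(S-PTTL)4 = dirhodium tetrakis[N-phthaloyl-(S)-tert-leucinate] (1 mol %), toluene, −60 °C, slow addition of 9
Reagents that add atoms: none
Why: Rh2(S-PTTL)4 expels N2 from 9 to give the donor/acceptor carbene 10, whose electrophilic carbon (future C3) takes up one of the two O–CH2–Ar hydrogens of the future C4 in a concerted but asynchronous three-centre insertion with hydride-transfer character. The closest known reaction type is the enantioselective intramolecular 1,5 C–H insertion of methyl 2-(benzyloxy)phenyldiazoacetates under chiral dirhodium tetracarboxylate catalysis, which gives cis-2-aryl-2,3-dihydrobenzofuran-3-carboxylates. The one ring formed, the temporary dihydrofuran, closes by the C3–C4 bond itself through a five-membered cyclic transition state, the normal preference of rhodium carbenes, and a four-membered oxonium ylide is out of reach. Both stereocentres come from the catalyst: the phthalimido walls of the tert-leucinate ligands decide which carbene face is open and which prochiral hydrogen is presented, and the transition state that turns ring A away from the catalyst face gives the cis (2R,3S) ester as the kinetic product. The step needs site selectivity, secured because this CH2 is the only C–H within 1,5 reach and is activated by the ether oxygen and the para-silyloxy ring A, while the substrate holds no alkene and its silyl and pivaloyl C–H bonds are remote and unactivated. It also needs C3 to hold its configuration, which the base-free medium at −60 °C should secure.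

Step 9
Reactants: 11 methyl (2R,3S)-cis-6-(tert-butyldimethylsilyloxy)-2-[2-(pivaloyloxy)-4-(triisopropylsilyloxy)phenyl]-2,3-dihydrobenzofuran-3-carboxylate
Product: 12 2-[(2R,3R)-cis-6-(tert-butyldimethylsilyloxy)-3-(hydroxymethyl)-2,3-dihydrobenzofuran-2-yl]-5-(triisopropylsilyloxy)phenol
Conditions: i-Bu2AlH (5 equiv), CH2Cl2, −78 to −40 °C; aq. potassium sodium tartrate
Reagents that add atoms: none
Why: Non-basic hydride reduction with i-Bu2AlH turns the methyl ester into the CH2OH group (future C2) and cleaves the aryl pivalate in one operation, and at low temperature it should outrun enolisation, so the epimerisable C3 and the cis relationship are kept (the descriptor at C3 changes only through priorities).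

Step 10
Reactants: 12 2-[(2R,3R)-cis-6-(tert-butyldimethylsilyloxy)-3-(hydroxymethyl)-2,3-dihydrobenzofuran-2-yl]-5-(triisopropylsilyloxy)phenol
Product: 13 (6aR,11aR)-9-(tert-butyldimethylsilyloxy)-3-(triisopropylsilyloxy)-6a,11a-dihydro-6H-benzofuro[3,2-c]chromene (cis-pterocarpan)
Conditions: PPh3, DIAD, THF (0.01 M), 0 °C to rt
Reagents that add atoms: none
Why: Intramolecular Mitsunobu etherification (6-exo-tet); only the ring A phenol is free because O2' is still locked in the dihydrofuran, and the cis geometry places it over the activated CH2OH, so O1–C2 closes ring C without touching either stereocentre.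

Step 11
Reactants: 13 (6aR,11aR)-9-(tert-butyldimethylsilyloxy)-3-(triisopropylsilyloxy)-6a,11a-dihydro-6H-benzofuro[3,2-c]chromene
Product: 14 5-(tert-butyldimethylsilyloxy)-2-[(3R)-7-(triisopropylsilyloxy)chroman-3-yl]phenol
Conditions: H2 (1 atm), 10% Pd/C, EtOAc–EtOH 1:1, rt
Reagents that add atoms: none
Why: Catalytic hydrogenolysis of a pterocarpan to a 2'-hydroxyisoflavan; C4–O2' is the only benzylic C–O bond, its cleavage turns C4 into a methylene and frees the 2'-OH, and the neutral medium avoids ionisation and elimination to an isoflav-3-ene, so C3 should stay (R).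

Step 12
Reactants: 15 2-methylbut-3-en-2-ol
Product: 17 tert-butyl 2-methylbut-3-en-2-yl carbonate, via lithium alkoxide 16 (not isolated)
Conditions: n-BuLi, THF, −78 to 0 °C; Boc2O, 0 °C to rt
Reagents that add atoms: di-tert-butyl dicarbonate, SMILES CC(C)(C)OC(=O)OC(=O)OC(C)(C)C
Why: Alkoxide acylation with Boc2O, the usual preparation of tertiary allylic carbonates for palladium-catalysed allylation.

Step 13
Reactants: 14 5-(tert-butyldimethylsilyloxy)-2-[(3R)-7-(triisopropylsilyloxy)chroman-3-yl]phenol; 17 tert-butyl 2-methylbut-3-en-2-yl carbonate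
Product: 18 (3R)-3-[4-(tert-butyldimethylsilyloxy)-2-(2-methylbut-3-en-2-yloxy)phenyl]-7-(triisopropylsilyloxy)chroman
Conditions: Pd(PPh3)4 (5 mol %), THF, 0 °C
Reagents that add atoms: none
Why: Tsuji–Trost O-allylation; zerovalent palladium ionises the tertiary carbonate with loss of CO2, the released tert-butoxide deprotonates the only free phenol, and under kinetic control at low temperature the phenoxide attacks the more substituted allyl terminus to give the 1,1-dimethylallyl ether.

Step 14
Reactants: 18 (3R)-3-[4-(tert-butyldimethylsilyloxy)-2-(2-methylbut-3-en-2-yloxy)phenyl]-7-(triisopropylsilyloxy)chroman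
Product: 19 3-(2-methylbut-3-en-2-yloxy)-4-[(3R)-7-(triisopropylsilyloxy)chroman-3-yl]phenol
Conditions: K2CO3 (0.3 equiv), MeOH–THF, 0 °C, stopped when 18 is consumed
Reagents that add atoms: none
Why: Base-catalysed methanolysis of an aryl silyl ether; attack at silicon is much slower for triisopropylsilyl than for tert-butyldimethylsilyl, both ethers are flanked only by hydrogens at this stage, and the tertiary allyl ether is inert to base, so the 4'-OH should be released alone.

Step 15
Reactants: 19 3-(2-methylbut-3-en-2-yloxy)-4-[(3R)-7-(triisopropylsilyloxy)chroman-3-yl]phenol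
Product: 21 2-(3-methylbut-2-enyl)-4-[(3R)-7-(triisopropylsilyloxy)chroman-3-yl]benzene-1,3-diol, via ortho-dienone 20 (not isolated)
Conditions: PhNEt2, 120 °C, argon
Reagents that add atoms: none
Why: Aromatic Claisen rearrangement; of the two positions ortho to O2' only C3' carries hydrogen, so the [3,3] shift with allyl inversion places a prenyl group there via dienone 20, which rearomatises to the 2'-phenol, and the amine solvent buffers traces of acid that would cyclise the prenylphenol.

Step 16
Reactants: 21 2-(3-methylbut-2-enyl)-4-[(3R)-7-(triisopropylsilyloxy)chroman-3-yl]benzene-1,3-diol; 22 3-methylbut-2-enal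
Product: 24 2,2-dimethyl-8-(3-methylbut-2-enyl)-6-[(3R)-7-(triisopropylsilyloxy)chroman-3-yl]-2H-chromen-7-ol, via ortho-quinone methide 23 (not isolated)
Conditions: ethylenediammonium diacetate (10 mol %), toluene, reflux
Reagents that add atoms: none
Why: Formal [3+3] chromene annulation (Knoevenagel-type condensation, then oxa-6π electrocyclisation); C5' is the only free nucleophilic position of ring B, ortho to 4'-OH and para to 2'-OH, so condensation gives quinone methide 23, which closes through O4', while ring A cannot react because its phenol is silylated.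

Step 17
Reactants: 24 2,2-dimethyl-8-(3-methylbut-2-enyl)-6-[(3R)-7-(triisopropylsilyloxy)chroman-3-yl]-2H-chromen-7-ol
Product: 25 (3R)-3-[7-hydroxy-2,2-dimethyl-8-(3-methylbut-2-enyl)-2H-chromen-6-yl]chroman-7-ol (CNP0331403.1)
Conditions: n-Bu4NF, AcOH (1:1), THF, 0 °C
Reagents that add atoms: none
Why: Fluoride-mediated desilylation driven by Si–F bond formation; buffering with AcOH keeps the medium near neutral, so chromene, prenyl group and C3 should be unaffected.

## Compound list

1 | 2,4-dihydroxyphenylacetic acid | OC(=O)Cc1ccc(O)cc1O | starting material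
2 | methyl 2-(2,4-dihydroxyphenyl)acetate | COC(=O)Cc1ccc(O)cc1O | intermediate
3 | methyl 2-[4-(tert-butyldimethylsilyloxy)-2-hydroxyphenyl]acetate | COC(=O)Cc1ccc(O[Si](C)(C)C(C)(C)C)cc1O | intermediate
4 | 2,4-dihydroxybenzaldehyde | O=Cc1ccc(O)cc1O | starting material
5 | 2-hydroxy-4-(triisopropylsilyloxy)benzaldehyde | O=Cc1ccc(O[Si](C(C)C)(C(C)C)C(C)C)cc1O | intermediate
6 | 2-formyl-5-(triisopropylsilyloxy)phenyl pivalate | O=Cc1ccc(O[Si](C(C)C)(C(C)C)C(C)C)cc1OC(=O)C(C)(C)C | intermediate
7 | 2-(hydroxymethyl)-5-(triisopropylsilyloxy)phenyl pivalate | OCc1ccc(O[Si](C(C)C)(C(C)C)C(C)C)cc1OC(=O)C(C)(C)C | intermediate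
8 | methyl 2-[4-(tert-butyldimethylsilyloxy)-2-{[2-(pivaloyloxy)-4-(triisopropylsilyloxy)phenyl]methoxy}phenyl]acetate | COC(=O)Cc1ccc(O[Si](C)(C)C(C)(C)C)cc1OCc1ccc(O[Si](C(C)C)(C(C)C)C(C)C)cc1OC(=O)C(C)(C)C | intermediate
9 | methyl 2-diazo-2-[4-(tert-butyldimethylsilyloxy)-2-{[2-(pivaloyloxy)-4-(triisopropylsilyloxy)phenyl]methoxy}phenyl]acetate | COC(=O)C(=[N+]=[N-])c1ccc(O[Si](C)(C)C(C)(C)C)cc1OCc1ccc(O[Si](C(C)C)(C(C)C)C(C)C)cc1OC(=O)C(C)(C)C | intermediate
10 | rhodium carbene derived from 9 (Rh stands for the Rh2(S-PTTL)4 unit) | COC(=O)C(=[Rh])c1ccc(O[Si](C)(C)C(C)(C)C)cc1OCc1ccc(O[Si](C(C)C)(C(C)C)C(C)C)cc1OC(=O)C(C)(C)C | intermediate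
11 | methyl (2R,3S)-cis-6-(tert-butyldimethylsilyloxy)-2-[2-(pivaloyloxy)-4-(triisopropylsilyloxy)phenyl]-2,3-dihydrobenzofuran-3-carboxylate | COC(=O)[C@H]1c2ccc(O[Si](C)(C)C(C)(C)C)cc2O[C@H]1c1ccc(O[Si](C(C)C)(C(C)C)C(C)C)cc1OC(=O)C(C)(C)C | intermediate
12 | 2-[(2R,3R)-cis-6-(tert-butyldimethylsilyloxy)-3-(hydroxymethyl)-2,3-dihydrobenzofuran-2-yl]-5-(triisopropylsilyloxy)phenol | OC[C@H]1c2ccc(O[Si](C)(C)C(C)(C)C)cc2O[C@H]1c1ccc(O[Si](C(C)C)(C(C)C)C(C)C)cc1O | intermediate
13 | (6aR,11aR)-9-(tert-butyldimethylsilyloxy)-3-(triisopropylsilyloxy)-6a,11a-dihydro-6H-benzofuro[3,2-c]chromene | C1[C@H]2c3ccc(O[Si](C)(C)C(C)(C)C)cc3O[C@H]2c2ccc(O[Si](C(C)C)(C(C)C)C(C)C)cc2O1 | intermediate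
14 | 5-(tert-butyldimethylsilyloxy)-2-[(3R)-7-(triisopropylsilyloxy)chroman-3-yl]phenol | CC(C)(C)[Si](C)(C)Oc1ccc([C@@H]2COc3cc(O[Si](C(C)C)(C(C)C)C(C)C)ccc3C2)c(O)c1 | intermediate
15 | 2-methylbut-3-en-2-ol | CC(C)(O)C=C | starting material
16 | lithium 2-methylbut-3-en-2-olate | [Li+].CC(C)([O-])C=C | intermediate
17 | tert-butyl 2-methylbut-3-en-2-yl carbonate | CC(C)(C)OC(=O)OC(C)(C)C=C | intermediate
18 | (3R)-3-[4-(tert-butyldimethylsilyloxy)-2-(2-methylbut-3-en-2-yloxy)phenyl]-7-(triisopropylsilyloxy)chroman | C=CC(C)(C)Oc1cc(O[Si](C)(C)C(C)(C)C)ccc1[C@@H]1COc2cc(O[Si](C(C)C)(C(C)C)C(C)C)ccc2C1 | intermediate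
19 | 3-(2-methylbut-3-en-2-yloxy)-4-[(3R)-7-(triisopropylsilyloxy)chroman-3-yl]phenol | C=CC(C)(C)Oc1cc(O)ccc1[C@@H]1COc2cc(O[Si](C(C)C)(C(C)C)C(C)C)ccc2C1 | intermediate
20 | 5-hydroxy-6-(3-methylbut-2-enyl)-2-[(3R)-7-(triisopropylsilyloxy)chroman-3-yl]cyclohexa-2,4-dien-1-one (C6 undefined) | CC(C)=CCC1C(O)=CC=C([C@@H]2COc3cc(O[Si](C(C)C)(C(C)C)C(C)C)ccc3C2)C1=O | intermediate
21 | 2-(3-methylbut-2-enyl)-4-[(3R)-7-(triisopropylsilyloxy)chroman-3-yl]benzene-1,3-diol | CC(C)=CCc1c(O)ccc([C@@H]2COc3cc(O[Si](C(C)C)(C(C)C)C(C)C)ccc3C2)c1O | intermediate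
22 | 3-methylbut-2-enal | CC(C)=CC=O | starting material
23 | ortho-quinone methide: 3-hydroxy-2-(3-methylbut-2-enyl)-6-(3-methylbut-2-enylidene)-4-[(3R)-7-(triisopropylsilyloxy)chroman-3-yl]cyclohexa-2,4-dien-1-one | CC(C)=CC=C1C=C([C@@H]2COc3cc(O[Si](C(C)C)(C(C)C)C(C)C)ccc3C2)C(O)=C(CC=C(C)C)C1=O | intermediate
24 | 2,2-dimethyl-8-(3-methylbut-2-enyl)-6-[(3R)-7-(triisopropylsilyloxy)chroman-3-yl]-2H-chromen-7-ol | CC(C)=CCc1c(O)c([C@@H]2COc3cc(O[Si](C(C)C)(C(C)C)C(C)C)ccc3C2)cc2c1OC(C)(C)C=C2 | intermediate
25 | (3R)-3-[7-hydroxy-2,2-dimethyl-8-(3-methylbut-2-enyl)-2H-chromen-6-yl]chroman-7-ol | CC(C)=CCc1c(O)c([C@@H]2COc3cc(O)ccc3C2)cc2c1OC(C)(C)C=C2 | target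

## Step count and risks

Total step count: 17.
Longest linear sequence: 14 steps, from 4 through steps 3–11 and 13–17 to 25.

**Step 8.**
- What may go wrong: the ortho-pivaloyloxy group crowds the C4–H bonds. This could slow insertion, so that carbene dimerisation gains ground. It could also loosen the fit in the catalyst pocket, so that facial and cis selectivity erode.
- Fallback: the same C3–C4 bond is formed by auxiliary-controlled enolate benzylation (Evans alkylation), setting out from 3 and 7 and returning at 14.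
- Phenol 3 is etherified with benzyl alcohol (PPh3, DIAD, THF) to methyl 2-[2-(benzyloxy)-4-(tert-butyldimethylsilyloxy)phenyl]acetate F1.
- Me3SnOH in 1,2-dichloroethane at 70 °C cleaves the methyl ester without attacking the aryl silyl ether, giving 2-[2-(benzyloxy)-4-(tert-butyldimethylsilyloxy)phenyl]acetic acid F2.
- Activation with PivCl/Et3N and addition of lithiated (R)-4-benzyloxazolidin-2-one gives (4R)-4-benzyl-3-{2-[2-(benzyloxy)-4-(tert-butyldimethylsilyloxy)phenyl]acetyl}oxazolidin-2-one F3.
- Alcohol 7 is converted under Appel conditions (CBr4, PPh3, CH2Cl2, 0 °C) into 2-(bromomethyl)-5-(triisopropylsilyloxy)phenyl pivalate F4, which is used at once.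
- Treatment of F3 with NaN(SiMe3)2 in THF at −78 °C and then with F4 should give (4R)-4-benzyl-3-{(2R)-2-[2-(benzyloxy)-4-(tert-butyldimethylsilyloxy)phenyl]-3-[2-(pivaloyloxy)-4-(triisopropylsilyloxy)phenyl]propanoyl}oxazolidin-2-one F5. The benzyl group of the auxiliary shields one face of the chelated Z-enolate.
- Excess LiBH4 in THF–MeOH removes the auxiliary and the pivalate to give (2R)-2-[2-(benzyloxy)-4-(tert-butyldimethylsilyloxy)phenyl]-3-[2-hydroxy-4-(triisopropylsilyloxy)phenyl]propan-1-ol F6.
- Mitsunobu closure (PPh3, DIAD) gives (3R)-3-[2-(benzyloxy)-4-(tert-butyldimethylsilyloxy)phenyl]-7-(triisopropylsilyloxy)chroman F7.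
- H2 over Pd/C in EtOAc cleaves the benzyl ether to 14.

**Step 13.**
- What may go wrong: the hindered 2'-phenoxide captures the allylpalladium species slowly. This leaves time for re-ionisation of the tertiary ether and drift to the linear O-prenyl isomer or to C-allylation.
- Fallback: the tertiary ether is built in two stages without palladium allyl chemistry, setting out from 14 and returning at 18.
- Copper-catalysed propargylic etherification with 3-chloro-3-methylbut-1-yne (CuCl2 cat., DBU, dry MeCN, 0 °C) should give (3R)-3-[4-(tert-butyldimethylsilyloxy)-2-(2-methylbut-3-yn-2-yloxy)phenyl]-7-(triisopropylsilyloxy)chroman F8.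
- Semi-hydrogenation of F8 (H2, Pd/CaCO3 poisoned with Pb(OAc)2, quinoline, EtOAc) gives 18.

**Step 14.**
- What may go wrong: discrimination between the two aryl silyl ethers is incomplete, so the ring A protecting group is lost along with the ring B one.
- Fallback: selective deprotection is replaced by selective reprotection after the Claisen step has made the three phenols sterically different, setting out from 18 and returning at 21.
- n-Bu4NF in THF removes both silyl groups to give 3-(2-methylbut-3-en-2-yloxy)-4-[(3R)-7-hydroxychroman-3-yl]phenol F9.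
- Heating in PhNEt2 at 120 °C effects the same Claisen shift to 2-(3-methylbut-2-enyl)-4-[(3R)-7-hydroxychroman-3-yl]benzene-1,3-diol F10.
- One equivalent of TIPSCl with imidazole at 0 °C should take the 7-OH, the only phenol flanked by two hydrogens, to give 21.

Further compounds
F1 | step 8 | methyl 2-[2-(benzyloxy)-4-(tert-butyldimethylsilyloxy)phenyl]acetate | COC(=O)Cc1ccc(O[Si](C)(C)C(C)(C)C)cc1OCc1ccccc1
F2 | step 8 | 2-[2-(benzyloxy)-4-(tert-butyldimethylsilyloxy)phenyl]acetic acid | OC(=O)Cc1ccc(O[Si](C)(C)C(C)(C)C)cc1OCc1ccccc1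
F3 | step 8 | (4R)-4-benzyl-3-{2-[2-(benzyloxy)-4-(tert-butyldimethylsilyloxy)phenyl]acetyl}oxazolidin-2-one | O=C(Cc1ccc(O[Si](C)(C)C(C)(C)C)cc1OCc1ccccc1)N1[C@H](Cc2ccccc2)COC1=O
F4 | step 8 | 2-(bromomethyl)-5-(triisopropylsilyloxy)phenyl pivalate | BrCc1ccc(O[Si](C(C)C)(C(C)C)C(C)C)cc1OC(=O)C(C)(C)C
F5 | step 8 | (4R)-4-benzyl-3-{(2R)-2-[2-(benzyloxy)-4-(tert-butyldimethylsilyloxy)phenyl]-3-[2-(pivaloyloxy)-4-(triisopropylsilyloxy)phenyl]propanoyl}oxazolidin-2-one | O=C([C@H](Cc1ccc(O[Si](C(C)C)(C(C)C)C(C)C)cc1OC(=O)C(C)(C)C)c1ccc(O[Si](C)(C)C(C)(C)C)cc1OCc1ccccc1)N1[C@H](Cc2ccccc2)COC1=O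
F6 | step 8 | (2R)-2-[2-(benzyloxy)-4-(tert-butyldimethylsilyloxy)phenyl]-3-[2-hydroxy-4-(triisopropylsilyloxy)phenyl]propan-1-ol | OC[C@H](Cc1ccc(O[Si](C(C)C)(C(C)C)C(C)C)cc1O)c1ccc(O[Si](C)(C)C(C)(C)C)cc1OCc1ccccc1
F7 | step 8 | (3R)-3-[2-(benzyloxy)-4-(tert-butyldimethylsilyloxy)phenyl]-7-(triisopropylsilyloxy)chroman | CC(C)(C)[Si](C)(C)Oc1ccc([C@@H]2COc3cc(O[Si](C(C)C)(C(C)C)C(C)C)ccc3C2)c(OCc2ccccc2)c1
F8 | step 13 | (3R)-3-[4-(tert-butyldimethylsilyloxy)-2-(2-methylbut-3-yn-2-yloxy)phenyl]-7-(triisopropylsilyloxy)chroman | C#CC(C)(C)Oc1cc(O[Si](C)(C)C(C)(C)C)ccc1[C@@H]1COc2cc(O[Si](C(C)C)(C(C)C)C(C)C)ccc2C1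
F9 | step 14 | 3-(2-methylbut-3-en-2-yloxy)-4-[(3R)-7-hydroxychroman-3-yl]phenol | C=CC(C)(C)Oc1cc(O)ccc1[C@@H]1COc2cc(O)ccc2C1
F10 | step 14 | 2-(3-methylbut-2-enyl)-4-[(3R)-7-hydroxychroman-3-yl]benzene-1,3-diol | CC(C)=CCc1c(O)ccc([C@@H]2COc3cc(O)ccc3C2)c1O
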